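## Retrosynthetic overview

- **Feature:** in the cyclopentenone ring the tertiary carbinol C5 is bonded to three oxygenated carbons: the ketone C1, the carbinol C4 and the acetoxy carbon C1′. With all three at the ketone level this is a triacyl carbinol, the pattern an acyl 1,2-shift leaves in a six-membered α-hydroxy trione.
- **Last disconnection:** one O1′-tethered hydride transfer from acetaldehyde to the (1′S)-hydroxyalkyl cyclopentenedione supplies the acetate, the C4–H bond and the C4/C5 configuration.
- **Setting C1′:** the enedione carbonyls react faster than the hindered side-chain ketone, so C1′ is set from the achiral triketone by a relay. One ring carbonyl is reduced enantioselectively, its chirality is passed to C1′ by a directed reduction, and the ring carbinol is re-oxidised.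
- **Key disconnection C4–C5:** the triketone comes from 3-hydroxy-3-tetradecylcyclohex-5-ene-1,2,4-trione by α-ketol ring contraction. The only ring is the arene ring, kept six-membered until that step makes it five-membered.
- **Precursor:** the trione comes from 2-hydroxy-3-tetradecyl-1,4-benzoquinone by enol hydroxylation. The quinone is made from 1,2,4-trimethoxybenzene and 1-bromotetradecane by C3 lithiation–alkylation, demethylation and oxidation.

Key step: step 5

Remark: the discussion uses target numbering (C1 ketone, C2=C3, C4 secondary carbinol, C5 tertiary carbinol, C1′ acetoxy carbon) while systematic names keep their own locants; the SMILES is read as 4S,5R,1′S, with O4 and O5 cis on the ring and O1′/O4 1,3-anti.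

## Route

Step 1
Reactants: 1 1,2,4-trimethoxybenzene; 2 1-bromotetradecane
Product: 4 1,2,4-trimethoxy-3-tetradecylbenzene, via 3-lithio-1,2,4-trimethoxybenzene 3 (not isolated)
Conditions: n-BuLi, THF, 0 °C to rt; then 2, DMPU, 0 to 40 °C
Reagents that add atoms: n-butyllithium, [Li]CCCC (lithium of 3 only)
Why: Directed ortho-metalation takes the C3–H that lies between the 2- and 4-methoxy groups, the most acidic and doubly coordinated site, and the aryllithium then displaces bromide from the unhindered primary halide by SN2.

Step 2
Reactants: 4 1,2,4-trimethoxy-3-tetradecylbenzene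
Product: 5 3-tetradecylbenzene-1,2,4-triol
Conditions: BBr3 (4 equiv), CH2Cl2, −78 °C to rt; degassed H2O, Ar
Reagents that add atoms: none
Why: Lewis-acid cleavage of aryl methyl ethers with BBr3 is general for polymethoxyarenes, the saturated chain is inert, and this order avoids exposing a 5,6-unsubstituted quinone to aqueous base.

Step 3
Reactants: 5 3-tetradecylbenzene-1,2,4-triol
Product: 6 2-hydroxy-3-tetradecylcyclohexa-2,5-diene-1,4-dione
Conditions: Ag2O, Na2SO4, Et2O, rt, dark; filtration
Reagents that add atoms: none
Why: Two-electron dehydrogenation of a hydroxyhydroquinone by Ag2O in dry ether is the classical neutral entry to hydroxy-1,4-benzoquinones, the para-quinone tautomer being favoured and the C3 alkyl group blocking self-condensation through that carbon.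

Step 4
Reactants: 6 2-hydroxy-3-tetradecylcyclohexa-2,5-diene-1,4-dione
Product: 8 3-hydroxy-3-tetradecylcyclohex-5-ene-1,2,4-trione (racemic), via hydroxy epoxide 7 (not isolated)
Conditions: dimethyldioxirane (acetone solution dried over 4 Å MS), CH2Cl2, −20 to 0 °C; volatiles removed cold, crude 8 used at once
Reagents that add atoms: dimethyldioxirane, CC1(C)OO1
Why: This is the dioxirane α-hydroxylation of an enolised β-dicarbonyl (Rubottom-type enol epoxidation), in which the electrophilic oxidant selects the donor-substituted C2=C3 enol bond over the doubly acceptor-substituted C5=C6 bond and hydroxy epoxide 7 collapses under neutral, nearly water-free conditions to the C2 ketone and the C3 tertiary alcohol, formed racemic and erased in step 5.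

Step 5
Reactants: 8 3-hydroxy-3-tetradecylcyclohex-5-ene-1,2,4-trione
Product: 9 2-hydroxy-2-pentadecanoylcyclopent-4-ene-1,3-dione (achiral)
Conditions: Sc(OTf)3 (10 mol %), 4 Å MS, MeCN–CH2Cl2, −20 °C to rt
Reagents that add atoms: none
Why: Sc(OTf)3 chelates the s-cis O1/O2 pair of the 1,2-dione, the C3 hydroxyl oxygen donates as its proton is passed on, and the C3–C4 σ bond moves over to C2, so that acyl carbon C4 becomes bonded to C2 (C5 of the target, hence the C4–C5 bond), C3 leaves the ring as the side-chain ketone C1′ and O2 ends as the tertiary hydroxyl. The reaction type is the α-ketol (acyloin) rearrangement with ring contraction, seen in the same acyl-shift mode when the six-membered hop α-acids contract to the five-membered iso-α-acids under divalent magnesium salts, and in a related mode in the Hooker oxidation of hydroxyquinones. The five-membered ring is closed by a suprafacial 1,2-shift through a three-centre transition state inside the six-membered ring, not by an end-to-end cyclisation, and C3 is extruded. No stereocentre is created, since racemic C3 becomes trigonal and the new carbinol carbon carries two identical ring acyl arms, so 9 is achiral. The step needs the right acceptor and the right migrating group: C2 is the most electrophilic and the chelated carbonyl, a shift of the tetradecyl group to C2 merely regenerates 8, a shift of C2 to the C4 carbonyl would retain the 1,2-dione, and because α-ketol shifts are reversible the system should drain to 9, the only isomer free of vicinal carbonyl repulsion. Dry, base-free conditions keep out hydration, benzilic acid type contraction, carbon-to-oxygen acyl transfer and retro-Claisen loss of the chain.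

Step 6
Reactants: 9 2-hydroxy-2-pentadecanoylcyclopent-4-ene-1,3-dione
Product: 10 (4S,5S)-4,5-dihydroxy-5-pentadecanoylcyclopent-2-en-1-one (ring hydroxyls trans, secondary hydroxyl cis to the acyl group; its carbinol carbon is C1 in target numbering)
Conditions: (R)-2-methyl-CBS-oxazaborolidine (C18H20BNO, 20 mol %), catecholborane (1.5 equiv), toluene–CH2Cl2, −78 °C; MeOH quench, pH 7 buffer
Reagents that add atoms: none
Why: This is a Corey–Bakshi–Shibata reduction used as a desymmetrisation, as known for 2,2-disubstituted cyclopentane-1,3-diones, in which the flat, electron-poor enedione carbonyls should react well before the acyclic ketone next to the quaternary carbon, hydride enters the ring face anti to the acyl chain (the hydroxyl side), and the (R)-catalyst, reading the quaternary carbon as large and the vinylic CH as small, picks the enantiotopic carbonyl that gives the (S)-carbinol.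

Step 7
Reactants: 10 (4S,5S)-4,5-dihydroxy-5-pentadecanoylcyclopent-2-en-1-one
Product: 11 (4S,5R)-4,5-dihydroxy-5-[(1S)-1-hydroxypentadecyl]cyclopent-2-en-1-one (ring hydroxyls trans)
Conditions: Me4NBH(OAc)3 (3 equiv), MeCN–AcOH 1:1, −30 °C; aq potassium sodium tartrate
Reagents that add atoms: none
Why: In this Evans–Saksena hydroxyl-directed reduction the reagent leaves unbound ketones alone, the secondary ring hydroxyl cis to the acyl group binds boron and passes hydride to C1′ through a chair with the tetradecyl chain equatorial to give the 1,3-anti diol, which is (1′S), and any hydride that strayed to the enone carbonyl would be undone in step 8.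

Step 8
Reactants: 11 (4S,5R)-4,5-dihydroxy-5-[(1S)-1-hydroxypentadecyl]cyclopent-2-en-1-one
Product: 12 2-hydroxy-2-[(1S)-1-hydroxypentadecyl]cyclopent-4-ene-1,3-dione
Conditions: activated MnO2 (excess), CH2Cl2, rt
Reagents that add atoms: none
Why: Allylic oxidation with MnO2 selects the ring carbinol next to the C=C over the saturated, neopentyl-type C1′ carbinol and the tertiary hydroxyl, so the two temporary ring stereocentres vanish and C1′ (S) remains as the only stereocentre.

Step 9
Reactants: 12 2-hydroxy-2-[(1S)-1-hydroxypentadecyl]cyclopent-4-ene-1,3-dione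
Product: 14 (1S)-1-[(1R,2S)-1,2-dihydroxy-5-oxocyclopent-3-en-1-yl]pentadecyl acetate (target), via acetaldehyde hemiacetal 13 (not isolated)
Conditions: SmI2 (0.3 equiv) premixed with MeCHO (10 equiv), THF, −10 °C, until the blue colour of divalent samarium is gone; then 12, −10 to 0 °C
Reagents that add atoms: acetaldehyde, CC=O
Why: In this Evans–Tishchenko reduction O1′ adds to acetaldehyde, trivalent samarium ties the hemiacetal oxygen of 13 to a ring carbonyl, and the hemiacetal hydrogen passes to that carbonyl through a chair with the tetradecyl chain equatorial, which gives the 1,3-anti relation (C4 chosen over C1, hence 5R), places hydride on the ring face that bears the side chain (hence 4S with O4 cis to O5) and leaves the acetate on O1′.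

## Compound list

1 | 1,2,4-trimethoxybenzene | COc1ccc(OC)c(OC)c1 | starting material
2 | 1-bromotetradecane | CCCCCCCCCCCCCCBr | starting material
3 | 3-lithio-1,2,4-trimethoxybenzene | [Li]c1c(OC)ccc(OC)c1OC | intermediate
4 | 1,2,4-trimethoxy-3-tetradecylbenzene | COc1ccc(OC)c(OC)c1CCCCCCCCCCCCCC | intermediate
5 | 3-tetradecylbenzene-1,2,4-triol | Oc1ccc(O)c(O)c1CCCCCCCCCCCCCC | intermediate
6 | 2-hydroxy-3-tetradecylcyclohexa-2,5-diene-1,4-dione | O=C1C=CC(=O)C(CCCCCCCCCCCCCC)=C1O | intermediate
7 | 1-hydroxy-6-tetradecyl-7-oxabicyclo[4.1.0]hept-3-ene-2,5-dione (racemic) | O=C1C=CC(=O)C2(CCCCCCCCCCCCCC)OC12O | intermediate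
8 | 3-hydroxy-3-tetradecylcyclohex-5-ene-1,2,4-trione (racemic) | O=C1C=CC(=O)C(O)(CCCCCCCCCCCCCC)C1=O | intermediate
9 | 2-hydroxy-2-pentadecanoylcyclopent-4-ene-1,3-dione (achiral) | CCCCCCCCCCCCCCC(=O)C1(O)C(=O)C=CC1=O | intermediate
10 | (4S,5S)-4,5-dihydroxy-5-pentadecanoylcyclopent-2-en-1-one | CCCCCCCCCCCCCCC(=O)[C@@]1(O)[C@@H](O)C=CC1=O | intermediate
11 | (4S,5R)-4,5-dihydroxy-5-[(1S)-1-hydroxypentadecyl]cyclopent-2-en-1-one | CCCCCCCCCCCCCC[C@H](O)[C@@]1(O)[C@@H](O)C=CC1=O | intermediate
12 | 2-hydroxy-2-[(1S)-1-hydroxypentadecyl]cyclopent-4-ene-1,3-dione | CCCCCCCCCCCCCC[C@H](O)C1(O)C(=O)C=CC1=O | intermediate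
13 | 2-hydroxy-2-[(1S)-1-(1-hydroxyethoxy)pentadecyl]cyclopent-4-ene-1,3-dione (present as its samarium alkoxide, hemiacetal carbon undefined) | CCCCCCCCCCCCCC[C@H](OC(C)O)C1(O)C(=O)C=CC1=O | intermediate
14 | (1S)-1-[(1R,2S)-1,2-dihydroxy-5-oxocyclopent-3-en-1-yl]pentadecyl acetate | CCCCCCCCCCCCCC[C@H](OC(C)=O)[C@@]1(O)C(=O)C=C[C@@H]1O | target

## Step count

Total step count: 9
Longest linear sequence: 9 steps (1 or 2 to 14)

## Steps most likely to fail

**Step 5.**
- What may go wrong: the shift may stall on a chelated or hydrated trione. It may also take another course, such as migration towards the C4 carbonyl, carbon-to-oxygen acyl transfer, or cleavage of the acyl chain from the product by traces of nucleophile.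
- Fallback: it sets out from 2, builds the acylcyclopentenedione without any ring contraction, and comes back at 9.
- Course: Mg in THF gives tetradecylmagnesium bromide F1, and CO2 followed by aqueous HCl gives pentadecanoic acid F2. SOCl2 gives pentadecanoyl chloride F3, and two equivalents of Ph3P=CH2 give 1-(triphenylphosphoranylidene)hexadecan-2-one F4. Wittig olefination of one carbonyl of maleic anhydride gives 5-(2-oxohexadecylidene)furan-2(5H)-one F5. The NaOMe-induced ylidenebutenolide rearrangement in MeOH gives 2-pentadecanoylcyclopent-4-ene-1,3-dione F6. Dioxirane hydroxylation of this fully enolised triketone at C2 gives 9.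

**Step 6.**
- What may go wrong: discrimination may be insufficient between ring and side-chain carbonyls, between the two ring faces, or between the enantiotopic carbonyls. Reduction may also run on past the mono-carbinol stage.
- Fallback: it sets out from 9, needs none of these selectivities, and comes back at 12.
- Course: all three carbonyls are reduced with excess BH3·SMe2 under stoichiometric (R)-2-methyl-CBS-oxazaborolidine (C18H20BNO). The side-chain ketone (quaternary carbon against n-alkyl) is read directly by the catalyst to give the (1′S)-carbinol. The ring carbinols form as an inconsequential mixture in 2-[(1S)-1-hydroxypentadecyl]cyclopent-4-ene-1,2,3-triol F7. Excess MnO2 then returns both allylic carbinols to the enedione 12, and steps 7 and 8 are dropped.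

**Step 9.**
- What may go wrong: the samarium alkoxide may cause retro-aldol cleavage of the C5–C1′ bond, with loss or scrambling of C1′. Residual divalent samarium may transfer an electron to the enedione, or the acetyl group may migrate after the hydride transfer.
- Fallback: it sets out from 12, separates reduction from acetylation, and comes back at 14.
- Course: O1′-directed reduction with Me4NBH(OAc)3 in MeCN–AcOH has the same facial and 1,3-anti logic and gives (4S,5S)-4,5-dihydroxy-5-[(1S)-1-hydroxypentadecyl]cyclopent-2-en-1-one F8. PhB(OH)2 with MgSO4 ties up the cis-4,5-diol under equilibrium control as the cyclic phenylboronate F9. Ac2O, pyridine and catalytic DMAP at 0 °C acetylate the only free hydroxyl to give the O1′-acetyl phenylboronate F10. Exchange with pinacol releases 14.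

## Further compounds

F1 | step 5 | tetradecylmagnesium bromide | CCCCCCCCCCCCCC[Mg]Br
F2 | step 5 | pentadecanoic acid | CCCCCCCCCCCCCCC(=O)O
F3 | step 5 | pentadecanoyl chloride | CCCCCCCCCCCCCCC(=O)Cl
F4 | step 5 | 1-(triphenylphosphoranylidene)hexadecan-2-one | CCCCCCCCCCCCCCC(=O)C=P(c1ccccc1)(c1ccccc1)c1ccccc1
F5 | step 5 | 5-(2-oxohexadecylidene)furan-2(5H)-one (alkene geometry immaterial) | CCCCCCCCCCCCCCC(=O)C=C1C=CC(=O)O1
F6 | step 5 | 2-pentadecanoylcyclopent-4-ene-1,3-dione (drawn as the triketone, enolised in fact) | CCCCCCCCCCCCCCC(=O)C1C(=O)C=CC1=O
F7 | step 6 | 2-[(1S)-1-hydroxypentadecyl]cyclopent-4-ene-1,2,3-triol (ring carbinols mixed) | CCCCCCCCCCCCCC[C@H](O)C1(O)C(O)C=CC1O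
F8 | step 9 | (4S,5S)-4,5-dihydroxy-5-[(1S)-1-hydroxypentadecyl]cyclopent-2-en-1-one (ring hydroxyls cis) | CCCCCCCCCCCCCC[C@H](O)[C@@]1(O)C(=O)C=C[C@@H]1O
F9 | step 9 | cyclic phenylboronate of the cis-4,5-diol of F8 | CCCCCCCCCCCCCC[C@H](O)[C@]12OB(c3ccccc3)O[C@H]1C=CC2=O
F10 | step 9 | O1′-acetate of F9 | CCCCCCCCCCCCCC[C@H](OC(C)=O)[C@]12OB(c3ccccc3)O[C@H]1C=CC2=O
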